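**Plan**

Numbering used below: C1 (benzoyl-bearing), C2 (C=O), C3, C4 (C=O), C5 (prenyl-bearing), C6 (CH2), C7 (CH), C8 (CMe2), C9 (C=O between C1 and C5); C10 (CH2 on C7), C11 (CH on C3), C12 (CMe2–OO), C13 (CH–OO), C14 (CH2 on C3), C15 (CMe2OOH).
Retrosynthesis: (i) C12–O, O–C13 and C15–O are cut (peroxyl radical cascade), leaving isopropenyl on C11 and prenyl on C3; (ii) C3–C11 is cut by a retro-Claisen that inserts O–CH2 between C4 and C12, so the seven-membered carbocycle C3–C4–C5–C6–C7–C10–C11 becomes a nine-membered allyl enol ether; (iii) then C1–C8 (cation–olefin), O4–CH2 (ether), C5–C6 (allylation of clusiaphenone B) and C10–C11 (Stille).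
Enabling feature: the C4 ketone lies in the seven-membered ring next to quaternary C3, and C3 carries C11–C12; with C12 as an isopropenyl carbon, O=C4–C3–C11–C12=CH2 is a γ,δ-unsaturated ketone, the product pattern of a [3,3] shift from the enol oxygen of C4.
Forward: acylphloroglucinol ring → quaternary C5 (asymmetric dearomative allylation) → nine-membered ether ring (Mitsunobu) → carbocycle C1–C9–C5–C6–C7–C8 (cation–olefin) → ring contraction 9 → 7 (Claisen, completes the homoadamantane) → 1,2-dioxepane and hydroperoxide (O2 cascade).
Stereochemistry: C5 from the chiral palladium catalyst; C7 and C1 from the ether tether in the cationic closure; C3 and C11 from the suprafacial shift inside the cage and the Z ring alkene; C13 from the cage-controlled peroxyl cyclization.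

Key step: step 9

Assumption: the sense of induction of the chiral ligand in step 6 cannot be predicted with certainty; the ligand enantiomer is chosen after the first run so that the (6S) dienone is formed.
Remark: enolised triketones are drawn as one tautomer throughout.

**Route**

Step 1
Reactants: 1 diethyl 2-(propan-2-ylidene)propanedioate
Product: 2 2-(propan-2-ylidene)propane-1,3-diol
Conditions: i-Bu2AlH (4.5 equiv), CH2Cl2, −78 to 0 °C; aq. potassium sodium tartrate
Reagents that add atoms: none
Why: Hydride reduction of both esters to the allylic diol (1,2-reduction; conjugate reduction is blocked by the β,β-dimethyl terminus of the alkylidene malonate).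

Step 2
Reactants: 2 2-(propan-2-ylidene)propane-1,3-diol
Product: 3 dimethyl 2-(propan-2-ylidene)propane-1,3-diyl biscarbonate
Conditions: ClCO2Me (2.5 equiv), pyridine, CH2Cl2, 0 °C
Reagents that add atoms: methyl chloroformate COC(=O)Cl
Why: Carbonate formation by acylation of both primary allylic alcohols, which turns them into leaving groups for zerovalent palladium.

Step 3
Reactants: 4 prop-2-yn-1-ol
Product: 6 (Z)-2-methyl-3-(tributylstannyl)prop-2-en-1-ol, via vinylmagnesium alkoxide 5 (not isolated)
Conditions: MeMgBr (2.2 equiv), CuI (10 mol %), Et2O, −10 °C to rt; then Bu3SnCl, 0 °C to rt; aq. NH4Cl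
Reagents that add atoms: methylmagnesium bromide C[Mg]Br; tributyltin chloride CCCC[Sn](Cl)(CCCC)CCCC
Why: Copper-catalysed anti-carbomagnesiation of the propargylic alkoxide passes through a five-membered magnesium chelate that places Mg cis to CH2O, and magnesium-to-tin exchange with retention fixes the Z geometry.

Step 4
Reactants: 6 (Z)-2-methyl-3-(tributylstannyl)prop-2-en-1-ol; 3 biscarbonate (3 equiv)
Product: 7 (4Z)-6-hydroxy-5-methyl-2-(propan-2-ylidene)hex-4-en-1-yl methyl carbonate
Conditions: Pd2(dba)3 (2.5 mol %), DMF, rt
Reagents that add atoms: none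
Why: Stille coupling of an allylic carbonate under neutral conditions (ionisation by zerovalent palladium, decarboxylation, vinyl transfer from tin, reductive elimination at the less hindered CH2 terminus) keeps the vinyl geometry, and the excess of 3 limits double coupling.

Step 5
Reactants: 8 phenyl(2,4,6-trihydroxyphenyl)methanone; 9 1-bromo-3-methylbut-2-ene (2.2 equiv)
Product: 10 clusiaphenone B
Conditions: KOH (10 % aq.), 0 °C
Reagents that add atoms: none
Why: Friedel–Crafts-type C-prenylation of the acylphloroglucinolate in water, where hydrogen bonding to the phenoxide oxygens directs the allylic bromide to the two free ring carbons.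

Step 6
Reactants: 10 clusiaphenone B; 7 chain carbonate
Product: 11 (6S)-2-benzoyl-3,5-dihydroxy-6-[(4Z)-6-hydroxy-5-methyl-2-(propan-2-ylidene)hex-4-en-1-yl]-4,6-bis(3-methylbut-2-en-1-yl)cyclohexa-2,4-dien-1-one
Conditions: Pd2(dba)3·CHCl3 (2.5 mol %), DACH-phenyl bisphosphine ligand [N,N′-trans-cyclohexane-1,2-diylbis(2-diphenylphosphinobenzamide)] (7.5 mol %, whichever enantiomer leads to the (6S) dienone), CH2Cl2, 0 °C
Reagents that add atoms: none
Why: Tsuji–Trost asymmetric allylic alkylation run as a catalytic asymmetric dearomatization: zerovalent palladium ionises the carbonate of 7, the acylphloroglucinolate attacks the CH2 terminus of the π-allyl at a prenylated ring carbon (O-allylation is reversible and funnels to carbon), and the chiral ligand pocket distinguishes the enantiotopic modes of attack (ring carbon and ring face), which sets the quaternary centre C5.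

Step 7
Reactants: 11 dearomatised dienone alcohol
Product: 12 (5S)-nine-membered cyclic allyl enol ether (ring C4–O–CH2–C12(Me)=C11H–C10H2–C7(=CMe2)–C6H2–C5 with Z ring alkene, fused to the 2-benzoyl-3-hydroxy-4-prenylcyclohexadienone at C4–C5)
Conditions: PPh3, DIAD, toluene (0.005 M, slow addition), 0 °C to rt
Reagents that add atoms: none
Why: Intramolecular Mitsunobu etherification (SN2 at the primary allylic carbon, high dilution): of the two enol oxygens next to C5 only O4 is a free vinylogous-acid OH, O9 and O2 being held in the hydrogen-bonded benzoyl triketone chelate, so O4 should close the nine-membered ring, whose Z alkene and three sp2 ring atoms ease the medium-ring closure.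

Step 8
Reactants: 12 nine-membered enol ether
Product: 13 bicyclo[3.3.1]nonane core (C1 benzoyl, C5 prenyl, C8 gem-dimethyl, C2 and C9 ketones, C3=C4 enol ether with prenyl on C3) whose O4 is joined to C7 through O–CH2–C12(Me)=C11H–C10H2 (Z alkene; C7–H exo and C10 endo)
Conditions: HCO2H/CH2Cl2 (1:4), 0 °C
Reagents that add atoms: none
Why: Biomimetic cation–olefin cyclization: reversible protonation of the tetrasubstituted C7=C8 alkene at C7 on its outer face gives the tertiary C8 cation, which the enol carbon C1 of the benzoyl triketone captures in a chair-like six-membered closure; the ether tether holds C10 over C4, so C8 can reach only C1 (not C3) and only with C10 endo, which sets C7 and C1, while conjugation of the enol ether to C2=O and the β-oxygen of the ring alkene make those two π-bonds the least basic in the molecule.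

Step 9
Reactants: 13 bridged nine-membered allyl enol ether
Product: 14 homoadamantane trione with isopropenyl on C11 (on the C4 side), prenyl on C3 and C5, benzoyl on C1
Conditions: toluene (degassed), BHT (cat.), 90 °C
Reagents that add atoms: none
Why: Thermal [3,3]-sigmatropic (Claisen) shift of the allyl enol ether C3=C4–O–CH2–C12(Me)=C11: the C3–C11 bond forms as the O–CH2 bond breaks, C4 becomes a ketone again and the former O–CH2 carbon becomes the =CH2 terminus of the isopropenyl group on C11. The closest known reactions are the O-to-C Claisen transfer of allyl groups in O-allylated bicyclo[3.3.1]nonane-trione enol ethers and the Claisen ring contraction of medium-ring allyl vinyl ethers. The seven-membered carbocycle C3–C4–C5–C6–C7–C10–C11 is closed by a concerted, suprafacial six-centre process (the four-atom tether C5–C6–C7–C10 spans positions 2 and 6 of the array), so the nine-membered ring loses O and CH2 and gains C3, which completes the homoadamantane. C3 is set because C11 can reach the enol ether only from its endo face (prenyl ends exo), and C11 is set by the Z ring alkene together with the O4 anchor, which hold C12 on the C4 side and the C11–H on the C2 side. The step needs the [3,3] path to C3 to win over ionisation with recombination at the CH2 terminus (a nine-membered carbocycle) and over Cope shifts of the C5 prenyl group; a neutral, non-polar, acid- and metal-free medium, the pre-organisation of C11 over C3 in the endo pocket of 13 and the release of medium-ring strain should secure this near 90 °C.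

Step 10
Reactants: 14 homoadamantane isopropenyl trione
Product: 16 target hydroperoxy-1,2-dioxepane CNP0215795.1, via triethylsilyl peroxide 15 (not isolated)
Conditions: Co(thd)2 (thd = 2,2,6,6-tetramethylheptane-3,5-dionate; 10 mol %), O2 (1 atm), Et3SiH (2.2 equiv), ClCH2CH2Cl, rt; then HCl (cat.), MeOH, 0 °C
Reagents that add atoms: dioxygen O=O
Why: Mukaiyama–Isayama peroxidation with peroxyl radical cyclization: a cobalt hydride transfers a hydrogen atom to the CH2 terminus of the 1,1-disubstituted isopropenyl group (faster than to the two trisubstituted prenyl alkenes), the tertiary C12 radical traps O2, the peroxyl radical adds 7-exo to C13 of the neighbouring C3 prenyl group, and the tertiary C15 radical traps a second O2 and is silylated; the dioxepane can close only with C13 anti to the C4 carbonyl, and in that geometry the CMe2 terminus points away from the cage (anti to C3), which corresponds to the C13 configuration of the target; acid methanolysis then frees the hydroperoxide.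

**Compound list**

1 | diethyl 2-(propan-2-ylidene)propanedioate | CCOC(=O)C(=C(C)C)C(=O)OCC | starting material
2 | 2-(propan-2-ylidene)propane-1,3-diol | CC(C)=C(CO)CO | intermediate
3 | dimethyl 2-(propan-2-ylidene)propane-1,3-diyl biscarbonate | COC(=O)OCC(COC(=O)OC)=C(C)C | intermediate
4 | prop-2-yn-1-ol | C#CCO | starting material
5 | (Z)-vinylmagnesium alkoxide, BrMg–CH=C(Me)–CH2OMgBr with Mg cis to CH2O | Br[Mg]/C=C(C)\CO[Mg]Br | intermediate
6 | (Z)-2-methyl-3-(tributylstannyl)prop-2-en-1-ol | CCCC[Sn](CCCC)(CCCC)/C=C(C)\CO | intermediate
7 | (4Z)-6-hydroxy-5-methyl-2-(propan-2-ylidene)hex-4-en-1-yl methyl carbonate | COC(=O)OCC(=C(C)C)C/C=C(C)\CO | intermediate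
8 | phenyl(2,4,6-trihydroxyphenyl)methanone | O=C(c1ccccc1)c1c(O)cc(O)cc1O | starting material
9 | 1-bromo-3-methylbut-2-ene (prenyl bromide) | CC(C)=CCBr | starting material
10 | clusiaphenone B, [2,4,6-trihydroxy-3,5-bis(3-methylbut-2-en-1-yl)phenyl](phenyl)methanone | CC(C)=CCc1c(O)c(CC=C(C)C)c(O)c(C(=O)c2ccccc2)c1O | intermediate
11 | (6S)-2-benzoyl-3,5-dihydroxy-6-[(4Z)-6-hydroxy-5-methyl-2-(propan-2-ylidene)hex-4-en-1-yl]-4,6-bis(3-methylbut-2-en-1-yl)cyclohexa-2,4-dien-1-one | CC(C)=CC[C@]1(CC(=C(C)C)C/C=C(C)\CO)C(O)=C(CC=C(C)C)C(O)=C(C(=O)c2ccccc2)C1=O | intermediate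
12 | (5S)-nine-membered cyclic allyl enol ether of 11: O4–CH2–C12(Me)=C11H–C10H2–C7(=CMe2)–C6H2–C5, Z ring alkene, fused at C4–C5 to the 2-benzoyl-3-hydroxy-4-prenyl dienone | CC(C)=CC[C@]12CC(=C(C)C)C/C=C(C)\COC1=C(CC=C(C)C)C(O)=C(C(=O)c1ccccc1)C2=O | intermediate
13 | 1-benzoyl-8,8-dimethyl-3,5-diprenylbicyclo[3.3.1]non-3-ene-2,9-dione whose C4 oxygen is bridged to C7 by O–CH2–C(Me)=CH–CH2 (Z); C7–H exo, bridge endo | CC(C)=CC[C@]12C[C@@H]3C/C=C(C)\COC1=C(CC=C(C)C)C(=O)[C@](C(=O)c1ccccc1)(C2=O)C3(C)C | intermediate
14 | homoadamantane trione: C1 benzoyl, C3 and C5 prenyl, C8 gem-dimethyl, C10–C11 bridge between C7 and C3, isopropenyl on C11 syn to C4=O | CC(C)=CC[C@]12C[C@@H]3C[C@H](C(C)=C)[C@](CC=C(C)C)(C1=O)C(=O)[C@](C(=O)c1ccccc1)(C2=O)C3(C)C | intermediate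
15 | C15 triethylsilyl peroxide of the target | CC(C)=CC[C@]12C[C@@H]3C[C@@H]4C(C)(C)OO[C@H](C(C)(C)OO[Si](CC)(CC)CC)C[C@@]4(C1=O)C(=O)[C@](C(=O)c1ccccc1)(C2=O)C3(C)C | intermediate
16 | CNP0215795.1: homoadamantane trione with 1,2-dioxepane C11–C12(Me2)–O–O–C13–C14–C3 and CMe2OOH on C13 (anti to C3) | CC(C)=CC[C@]12C[C@@H]3C[C@@H]4C(C)(C)OO[C@H](C(C)(C)OO)C[C@@]4(C1=O)C(=O)[C@](C(=O)c1ccccc1)(C2=O)C3(C)C | target

**Count and risks**

Total step count: 10. Longest linear sequence: 8 steps (steps 1, 2, 4, 6, 7, 8, 9, 10).

Steps most likely to fail:

Step 10. The C12 peroxyl radical may be captured by the cobalt/silane couple before the slow 7-exo closure, and facial control at C13 may be incomplete. The fallback sets out from 14. The same silylperoxidation is run so that it stops before cyclization (higher Co(thd)2 loading, 0 °C), which gives the open-chain C12 triethylsilyl peroxide F1. HCl in MeOH releases the tertiary C12 hydroperoxide F2. F2 is then cyclised in a metal-free peroxyl radical chain (di-tert-butyl hyponitrite as initiator, O2-saturated benzene, 40 °C, tert-butyl hydroperoxide as hydrogen donor), where no metal intercepts the peroxyl radical before the 7-exo addition and the second O2 capture. This returns to the route at 16.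

Step 7. Etherification may occur through the wrong enol oxygen (O9 of the benzoyl triketone), by SN2′ closure to a seven-membered ether, or between molecules. The fallback sets out from 11. BF3·OEt2 (CH2Cl2, 0 °C) locks O2 and the benzoyl oxygen as the difluoroboron chelate F3, which leaves O4–H as the only acidic enol. The Mitsunobu closure on F3 gives the chelated nine-membered ether F4. Aqueous NaOAc in EtOH at room temperature removes boron and returns to the route at 12.

Step 8. The acid may cleave or prematurely rearrange the allyl enol ether, the cation may be captured at oxygen instead of C1, or a prenyl group may cyclise onto an enol oxygen. The fallback sets out from 12 and reverses the order of the two events. Compound 12 is first heated (toluene, 90 °C), so that the Claisen contraction takes place on the monocyclic dienone and gives the bicyclo[4.3.1] triketone enol F5, which has no acid-labile enol ether and a quaternary C3. The C8-to-C1 cation–olefin closure is then run on F5 (HCO2H, 0 °C, short contact; the isopropenyl/prenyl pair must be kept from cation–olefin cyclization by the low temperature). This returns to the route at 14 and bypasses 13.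

**Further compounds**

F1 | step 10 | open-chain C12 triethylsilyl peroxide of 14 | CC(C)=CC[C@]12C[C@@H]3C[C@H](C(C)(C)OO[Si](CC)(CC)CC)[C@](CC=C(C)C)(C1=O)C(=O)[C@](C(=O)c1ccccc1)(C2=O)C3(C)C
F2 | step 10 | tertiary C12 hydroperoxide of 14 | CC(C)=CC[C@]12C[C@@H]3C[C@H](C(C)(C)OO)[C@](CC=C(C)C)(C1=O)C(=O)[C@](C(=O)c1ccccc1)(C2=O)C3(C)C
F3 | step 7 | difluoroboron chelate of 11 (boron between O2 and the benzoyl oxygen) | CC(C)=CC[C@]1(CC(=C(C)C)C/C=C(C)\CO)C(O)=C(CC=C(C)C)C2=C(C1=O)C(c1ccccc1)=[O+][B-](F)(F)O2
F4 | step 7 | difluoroboron chelate of 12 | CC(C)=CC[C@]12CC(=C(C)C)C/C=C(C)\COC1=C(CC=C(C)C)C1=C(C2=O)C(c2ccccc2)=[O+][B-](F)(F)O1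
F5 | step 8 | bicyclo[4.3.1] triketone enol from Claisen contraction of 12 (C3–C11 bond formed, C7=CMe2 retained, isopropenyl on C11) | CC(C)=CC[C@]12CC(=C(C)C)C[C@H](C(C)=C)[C@](CC=C(C)C)(C1=O)C(O)=C(C(=O)c1ccccc1)C2=O
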